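Amounts first: 10 µM of free catalyst faces 10 mM of substrate and 7.00 mM of coupling partner, and each round spends one coupling partner on one substrate.

substrate 10 mM; coupling partner 7.00 mM; free catalyst 10 µM

    substrate + catalyst intermediate B → catalyst intermediate C (k1 = 85000 M⁻¹ min⁻¹)
    coupling partner + free catalyst → catalyst intermediate A (k2 = 3900 M⁻¹ min⁻¹)
    coupling partner ⇌ dormant form (K3 = 1.9, k3 = 0.037 min⁻¹)
    catalyst intermediate C → free catalyst + target (k4 = 34 min⁻¹)
    catalyst intermediate A → by-product + catalyst intermediate B (k5 = 350 min⁻¹)

- the form that holds most of the catalyst when 10 % of the substrate are converted (catalyst intermediate B / catalyst intermediate C / free catalyst / catalyst intermediate A)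
- its share of the catalyst then
- factor on the rate of making target when 10 % of the substrate are converted if coupling partner is charged twice over
- factor on the rate when 10 % of the substrate are converted if free catalyst is charged at 100 µM instead

Put one round of the cycle on the board as a chain of waits, each wait being one over the pseudo-first-order constant of the step that ends it. At 10 % conversion, catalyst intermediate C waits 0.0294 min, A waits 0.00286 min and B waits 0.00131 min, which sum to 0.0336 min. Free catalyst waits one over k2 times c(coupling partner), and each form's share of the catalyst is its wait over the whole round.

The number to carry is the crossing level: the c(coupling partner) at which the wait at free catalyst equals the other waits together, 7.64 mM. Free catalyst's share is then the crossing level over the crossing level plus c(coupling partner).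

Both disputants take free catalyst as the resting state, but they enter different partner levels. The first says partner leaves in step with substrate, so 6.00 mM remains, below the crossing, and free catalyst holds 56.0 %.

The second says a round of 0.0763 min makes 1.00 mM of conversion take 7.63 min in this 10 µM flask. By this estimate the leak to dormant form removes 24.6 % of the partner over that time, with the way back neglected. That leaves 4.52 mM and a share of 62.8 %.

I side with the second, because this leak is larger than the 14.3 % of the charge that coupling takes. My reckoning stops at the share.

The forecast also takes the second side: free catalyst at 63 % (59 % to 67 %), a factor of 1.57 (1.45 to 1.7) for doubled partner, and 11.7 (11 to 12.4) for 100 µM of catalyst. Its ground is that “the dormant form drains it on the same timescale”.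

The simulation gives free catalyst at 63.0 %, catalyst intermediate C at 32.4 %, and factors of 1.58 and 11.7.

Through the crossing, that share reads as c(coupling partner) 4.49 mM in the 10 µM flask. The first disputant's region is the 100 µM flask: the same estimate puts the conversion at about 0.763 min and the leak at 2.78 %, the crossing rule gives 56.7 %, and that flask reads 56.6 %, below the low end of the forecast's range for the 10 µM flask. Two drains pull on the partner in the 10 µM flask. At 0.738 h, coupling with free catalyst uses it at 0.92 times the rate of its loss to dormant form, forward step alone.

The constants used here are those of an exercise; the rest is arithmetic.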